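A small charge of second end groups, 0.70 equiv in the dusk run, left 71.8% of the first end groups free and 20.2% in links at 25.0 min, while 4.1 equiv in the summer run turned that order round, so I looked for the charge at which the two stand level.

| flask | first end groups | second end groups | remark | time |
|---|---|---|---|---|
| dusk | 0.050 M | 0.70 equiv | run made earlier |  |
| winter | 0.050 M | 2.1 equiv | run made earlier |  |
| summer | 0.050 M | 4.1 equiv | run made earlier |  |
| oak | 0.050 M | 1.90 equiv |  | 50 min |
| alder | 0.050 M | 3.80 equiv |  | 50 min |
| ash | 0.050 M | 0.950 equiv |  | 50 min |

| run | time / min | links / % | first end groups / % |
|---|---|---|---|
| dusk | 2.00 | 2.8 | 95.7 |
| dusk | 6.00 | 8.8 | 89.0 |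
| dusk | 12.0 | 13.1 | 82.1 |
| dusk | 20.0 | 18.0 | 75.2 |
| dusk | 25.0 | 20.2 | 71.8 |
| winter | 5.00 | 17.8 | 75.8 |
| winter | 10.0 | 27.8 | 61.6 |
| winter | 15.0 | 35.2 | 54.0 |
| winter | 20.0 | 39.0 | 50.1 |
| winter | 25.0 | 40.8 | 48.9 |
| summer | 2.00 | 15.2 | 77.8 |
| summer | 4.00 | 25.7 | 64.5 |
| summer | 8.00 | 39.8 | 48.8 |
| summer | 12.0 | 47.2 | 40.9 |
| summer | 25.0 | 53.7 | 35.2 |

(readings scatter by 0.5 percentage points)

- the numbers in the tables scatter by 0.5 percentage points (one standard deviation)
- a reading or a percentage of links counts all its forms, free or not
- a reading of first end groups is of its free form alone

* which of these there is most of at the end, counted by the first end groups in it, oak (first end groups / links)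
* which of these there is most of at the end, counted by the first end groups in it, alder (first end groups / links)
* which of these there is most of at the end, counted by the first end groups in it, ash (first end groups / links)
* how much there is at the end of the one of these that leads, in percent of the first end groups charged: oak
* how much there is at the end of the one of these that leads, in percent of the first end groups charged: alder
* how much there is at the end of the one of these that leads, in percent of the first end groups charged: ash

 At summer's last reading, c(links) squared over c(first end groups) times c(second end groups), taking the latter as charge minus links, read 0.230, as if each link came out with a by-product that could reverse it. The gap in the balance, divided by the product of the two fractions, read 0.587, as if links held free first end groups. Setting the two fractions equal in these relations gave a level fraction of 44.3% and so the turning charge 2.37 equivalents, the charge of second end groups at which links and free first end groups stand level once the flask stalls.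

My one number is the charge divided by the turning charge: above one, links lead, and below one, first end groups lead. The winter run tests it, since it gave no input: at 0.887 it should favour first end groups, and it read 48.9% against 40.8%. For oak, alder and ash the number is 0.803, 1.61 and 0.401. It names a leader but gives no amount and no clock, and winter's links were still rising at 25.0 min, though these flasks run twice as long.

The forecast, reading the stall as “a reversible reaction with a coproduct”, named the same leaders: first end groups at 48.6% for oak, links at 52.2% for alder and first end groups at 61% for ash.

The flasks gave first end groups at 49.3% for oak, links at 50.1% for alder and first end groups at 61.9% for ash.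

    first end groups + links ⇌ idle adduct, settled at all times (K = 16.1 /M)
    first end groups + second end groups ⇌ links + by-product (K = 0.230, k = 0.424 /M/min)
    second end groups → decomposed reagent (k = 0.00946 /min)

In alder at 50.0 min, the link step relaxed with a half-life of 5.22 min, shorter than the 73 min half-life of second end groups going to decomposed reagent, and 54% of their charge was left. Second end groups left plus links came to 2.54 equivalents, above the turning charge of 2.37 equivalents, and links led. The same alder flask read at 2.0 h has 1.53 equivalents, below the turning charge, which favours first end groups. The computed flask holds 46.3% of them against 42.2% in links.

All runs come from a simulation with constants of no real substance; scatter was added.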